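**Remarks on the chemistry**
- Numbering: carotenoid numbering is used for the end ring (C1 = CMe2, C2 = CH2, C3 and C4 = the oxygenated carbons, C5 = CHMe, C6 = the CH that carries the chain, C7 = first chain carbon). "β face" is the ring face that carries the C6 side chain, "α face" the other one.
- Assumption: the target is made as drawn, the free bis(hydrogen sulfate) of the all-E polyene; it is released from its salt on an acid resin in the last operation and would be kept cold or stored as a salt.

## Retrosynthetic overview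
1. The target comes from the C2-symmetric tetrol by sulfation of the equatorial O4 of each ring cis-diol, both ends at once, directed by a temporary dibutylstannylene acetal.
2. The tetrol comes from a two-directional double Wittig reaction of the C10 trienedial (C12 to C12') with two molecules of one C15 ring phosphonium salt, itself made from a C13 ring enone.
3. The ring 3,4-cis-diol comes from the ring C3=C4 olefin by Woodward cis-hydroxylation on the β face, the face hindered by the axial C1 methyl.
4. The cyclohexene C1–C6 comes from an auxiliary-controlled Diels–Alder reaction of (E)-piperylene (C2, C3, C4, C5 and the C5 methyl) with an N-senecioyl oxazolidinone (C1 with both methyls, C6, C7). This is the only ring-forming step; both cyclohexane rings of the target stem from it and no ring of the skeleton is closed after it. C6 is epimerised to trans afterwards.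
5. Enabling feature: in each end ring the gem-dimethyl carbon C1 is bonded to the chain-bearing C6 (a senecioyl C1=C6 once C7 is a carbonyl), C5 carries a methyl, and C3/C4 carry cis oxygens that mark a former C3=C4 olefin. Ring atoms C2–C5 plus the C5 methyl are therefore piperylene, and the C2 axis lets one ring synthesis serve both ends.

Key step: step 2

## Route

Step 1
Reactants: 1 (S)-4-benzyloxazolidin-2-one; 2 3-methylbut-2-enoyl chloride
Product: 4 (S)-4-benzyl-3-(3-methylbut-2-enoyl)oxazolidin-2-one, via lithium amide 3 (not isolated)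
Conditions: n-BuLi, THF, −78 °C; then 2, −78 → 0 °C
Reagents that add atoms: none
Why: N-acylation of the lithiated oxazolidinone by the acid chloride, run without amine base so that the senecioyl group is not deconjugated through a vinylketene; no stereocentre is formed.

Step 2
Reactants: 4 (S)-4-benzyl-3-(3-methylbut-2-enoyl)oxazolidin-2-one; 5 (E)-penta-1,3-diene
Product: 6 (4S)-4-benzyl-3-{[(1S,2S)-2,6,6-trimethylcyclohex-3-en-1-yl]carbonyl}oxazolidin-2-one (cis adduct: C5 methyl and C6 acyl group cis)
Conditions: Et2AlCl (1.5 equiv), 5 (5 equiv), CH2Cl2, −40 → 0 °C; 1 M HCl quench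
Reagents that add atoms: none
Why: Proposed new method: excess Et2AlCl should turn imide 4 into the cationic chelate in which aluminium holds both carbonyl oxygens and the senecioyl unit is locked s-cis, and (E)-piperylene should add to this strongly activated dienophile in a concerted, asynchronous [4+2] cycloaddition (Diels–Alder reaction) in which the C1–C2 bond from the CH2 terminus of the diene to the β,β-dimethyl carbon runs ahead of the C5–C6 bond. The closest known reaction types are the Et2AlCl-promoted cycloadditions of N-crotonoyl oxazolidinones with piperylene and isoprene and the AlCl3-catalysed cycloaddition of mesityl oxide with piperylene, and what has not been shown is the combination, a β,β-disubstituted enoyl imide under auxiliary control. The six-membered ring C1–C6 is closed by the intermolecular cycloaddition itself, two sigma bonds (C1–C2 and C5–C6) being formed suprafacially on both partners without a tether, so no exo or endo ring-closure mode applies. C6 is set by the auxiliary, whose benzyl group covers the Cα-re face of the chelate so that the diene adds to the Cα-si face, and C5 is set by the endo orientation of the diene under the chelated carbonyl together with the E geometry of the diene, which places the C5 methyl cis to the acyl group. The step needs ortho regioselectivity, secured by the larger HOMO coefficient at the unsubstituted diene terminus, by the polarised β-carbon of the chelate and by the fact that the alternative would join the two most hindered carbons, endo selectivity, secured by the Lewis-acid-bound carbonyl, and π-facial selectivity, secured by the auxiliary. Minor isomers can be removed here because all adducts are diastereomeric imides, and the cis relation at C6 is corrected in step 4, so that only C5 has to be set correctly in this step.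

Step 3
Reactants: 6 cis adduct
Product: 7 [(1S,2S)-2,6,6-trimethylcyclohex-3-en-1-yl]methanol
Conditions: LiBH4, MeOH (1 equiv), THF, 0 °C → rt
Reagents that add atoms: none
Why: Reductive cleavage of the N-acyl oxazolidinone, hydride adding to the more electrophilic exocyclic carbonyl, should give the primary alcohol and return auxiliary 1; C5 and C6 are not touched.

Step 4
Reactants: 7 cis alcohol
Product: 9 (1R,2S)-2,6,6-trimethylcyclohex-3-ene-1-carbaldehyde (trans), via cis aldehyde 8 (not isolated)
Conditions: Dess–Martin periodinane, CH2Cl2, 0 °C → rt; aq. Na2S2O3/NaHCO3 wash; then DBU (0.2 equiv), CH2Cl2, rt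
Reagents that add atoms: none
Why: Dess–Martin oxidation gives cis aldehyde 8 and DBU should then equilibrate the enolisable C6 centre to the trans isomer, expected to be the more stable one with formyl and C5 methyl both equatorial, while C5 (allylic, not acidic) keeps the configuration set in step 2.

Step 5
Reactants: 9 trans aldehyde
Product: 10 (3E)-4-[(1R,2S)-2,6,6-trimethylcyclohex-3-en-1-yl]but-3-en-2-one
Conditions: (MeO)2P(O)CH2COCH3, NaH, THF, 0 °C; then 9, 0 → 40 °C
Reagents that add atoms: dimethyl (2-oxopropyl)phosphonate, COP(=O)(CC(C)=O)OC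
Why: Horner–Wadsworth–Emmons olefination with a stabilised ketophosphonate anion should give the E enone, and C6 stays trans because that is also its thermodynamic configuration under the basic conditions.

Step 6
Reactants: 10 enone
Product: 13 (3E)-4-[(1R,2R,3S,4R)-3,4-dihydroxy-2,6,6-trimethylcyclohexyl]but-3-en-2-one, via iodo acetate 11 (not isolated), via hydroxy acetate 12 (not isolated)
Conditions: I2, AgOAc, AcOH, rt, dark; then H2O (1.2 equiv), 90 °C; filter, evaporate; K2CO3 (cat.), MeOH, rt
Reagents that add atoms: silver acetate, CC(=O)[O-].[Ag+]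
Why: Woodward cis-hydroxylation: acetyl hypoiodite should put iodine on the less hindered α face of the ring olefin (anti to the axial C1 methyl), acetate opens the iodonium ion trans-diaxially at C3 from the β face to give 11, silver-assisted displacement of iodide by the neighbouring acetate gives the β-face acetoxonium ion, water opens it to 12 and methanolysis leaves the 3,4-cis-diol on the β face (the face OsO4 would avoid), which sets C3 and C4 as in the 2β,3β-dihydroxylation of steroidal 2-enes, while the electron-poor enone olefin does not react with the iodine electrophile.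

Step 7
Reactants: 13 diol enone
Product: 14 (1E)-1-[(1R,2R,3S,4R)-3,4-dihydroxy-2,6,6-trimethylcyclohexyl]-3-methylpenta-1,4-dien-3-ol (both epimers at the carbinol carbon)
Conditions: CH2=CHMgBr (4 equiv), THF, −20 → 0 °C; aq. NH4Cl
Reagents that add atoms: vinylmagnesium bromide, C=C[Mg]Br
Why: Grignard 1,2-addition to the methyl ketone, after the excess reagent has deprotonated the two hydroxyls, gives the tertiary allylic alcohol, whose new carbinol centre is formed unselectively and is destroyed in step 8.

Step 8
Reactants: 14 vinyl carbinol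
Product: 15 {(2E,4E)-5-[(1R,2R,3S,4R)-3,4-dihydroxy-2,6,6-trimethylcyclohexyl]-3-methylpenta-2,4-dien-1-yl}triphenylphosphonium bromide
Conditions: PPh3·HBr, MeOH, rt
Reagents that add atoms: triphenylphosphine hydrobromide, [Br-].c1ccc(cc1)[PH+](c1ccccc1)c1ccccc1
Why: Acid-promoted ionisation of the tertiary bis-allylic alcohol and SN1' capture of the pentadienyl cation at its unhindered CH2 terminus by PPh3 should give the conjugated allylic phosphonium salt (the usual vinyl-carbinol route to carotenoid Wittig salts), the ring hydroxyls being non-allylic and inert, and any 9Z isomer being equilibrated in step 9.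

Step 9
Reactants: 15 C15 phosphonium bromide (2.2 equiv); 16 (2E,4E,6E)-2,7-dimethylocta-2,4,6-trienedial
Product: 18 (3R,4S,5R,6R,3'R,4'S,5'R,6'R)-5,6,5',6'-tetrahydro-β,β-carotene-3,4,3',4'-tetrol, via ylide 17 (not isolated)
Conditions: 1,2-epoxybutane, EtOH, reflux, N2, dark
Reagents that add atoms: none
Why: Double Wittig olefination: bromide opens the epoxide to an alkoxide that forms the semistabilised ylide 17 without strong base, both C11=C12 bonds are built at the same time, Z isomers should equilibrate thermally to the favoured all-E polyene under the same conditions, and free hydroxyls are tolerated in carotenoid Wittig couplings of this type.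

Step 10
Reactants: 18 tetrol
Product: 21 (3R,4S,5R,6R,3'R,4'S,5'R,6'R)-5,6,5',6'-tetrahydro-β,β-carotene-3,4,3',4'-tetrol 4,4'-bis(hydrogen sulfate) (CNP0202532.2), via bis-stannylene acetal 19 (not isolated), via bis(trimethylammonium) salt 20 (not isolated)
Conditions: Bu2SnO (2.2 equiv), MeOH/toluene, 65 °C, evaporate; SO3·NMe3 (2.5 equiv), 1,4-dioxane, rt; then sulfonic acid cation-exchange resin (H+ form), MeOH/H2O, 0 °C; freeze-dry
Reagents that add atoms: sulfur trioxide–trimethylamine complex, C[N+](C)(C)S(=O)(=O)[O-]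
Why: Stannylene-acetal-directed sulfation: in the dibutylstannylene acetal of a cyclic cis-1,2-diol the equatorial oxygen is the nucleophilic one, as in the 3-O-sulfation of galactosides, so SO3·NMe3 should sulfate O4 and leave the axial, 1,3-diaxially hindered C3–OH free at both ends, Bu2SnO being returned on hydrolytic work-up and the resin exchanging trimethylammonium for protons.

## Compound list
1 | (S)-4-benzyloxazolidin-2-one | O=C1N[C@@H](Cc2ccccc2)CO1 | starting material
2 | 3-methylbut-2-enoyl chloride | CC(C)=CC(=O)Cl | starting material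
3 | lithium salt of 1 (N-lithio oxazolidinone) | [Li+].O=C1[N-][C@@H](Cc2ccccc2)CO1 | intermediate
4 | (S)-4-benzyl-3-(3-methylbut-2-enoyl)oxazolidin-2-one | CC(C)=CC(=O)N1[C@@H](Cc2ccccc2)COC1=O | intermediate
5 | (E)-penta-1,3-diene | C=C/C=C/C | starting material
6 | (4S)-4-benzyl-3-{[(1S,2S)-2,6,6-trimethylcyclohex-3-en-1-yl]carbonyl}oxazolidin-2-one | O=C(N1[C@@H](Cc2ccccc2)COC1=O)[C@H]3[C@@H](C)C=CCC3(C)C | intermediate
7 | [(1S,2S)-2,6,6-trimethylcyclohex-3-en-1-yl]methanol | OC[C@H]1[C@@H](C)C=CCC1(C)C | intermediate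
8 | (1S,2S)-2,6,6-trimethylcyclohex-3-ene-1-carbaldehyde (cis) | O=C[C@H]1[C@@H](C)C=CCC1(C)C | intermediate
9 | (1R,2S)-2,6,6-trimethylcyclohex-3-ene-1-carbaldehyde (trans) | O=C[C@@H]1[C@@H](C)C=CCC1(C)C | intermediate
10 | (3E)-4-[(1R,2S)-2,6,6-trimethylcyclohex-3-en-1-yl]but-3-en-2-one | CC(=O)/C=C/[C@@H]1[C@@H](C)C=CCC1(C)C | intermediate
11 | (3E)-4-[(1R,2R,3R,4R)-4-acetoxy-3-iodo-2,6,6-trimethylcyclohexyl]but-3-en-2-one (3β-acetoxy, 4α-iodo, trans-diaxial) | CC(=O)/C=C/[C@@H]1[C@@H](C)[C@@H](I)[C@H](OC(C)=O)CC1(C)C | intermediate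
12 | (3E)-4-[(1R,2R,3S,4R)-4-acetoxy-3-hydroxy-2,6,6-trimethylcyclohexyl]but-3-en-2-one (drawn as the axial 3-acetate; which oxygen holds the acetyl is immaterial, it is cleaved in the same step) | CC(=O)/C=C/[C@@H]1[C@@H](C)[C@H](O)[C@H](OC(C)=O)CC1(C)C | intermediate
13 | (3E)-4-[(1R,2R,3S,4R)-3,4-dihydroxy-2,6,6-trimethylcyclohexyl]but-3-en-2-one | CC(=O)/C=C/[C@@H]1[C@@H](C)[C@H](O)[C@H](O)CC1(C)C | intermediate
14 | (1E)-1-[(1R,2R,3S,4R)-3,4-dihydroxy-2,6,6-trimethylcyclohexyl]-3-methylpenta-1,4-dien-3-ol (carbinol epimers) | C=CC(C)(O)/C=C/[C@@H]1[C@@H](C)[C@H](O)[C@H](O)CC1(C)C | intermediate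
15 | {(2E,4E)-5-[(1R,2R,3S,4R)-3,4-dihydroxy-2,6,6-trimethylcyclohexyl]-3-methylpenta-2,4-dien-1-yl}triphenylphosphonium bromide | C/C(=C\C[P+](c1ccccc1)(c1ccccc1)c1ccccc1)/C=C/[C@@H]2[C@@H](C)[C@H](O)[C@H](O)CC2(C)C.[Br-] | intermediate
16 | (2E,4E,6E)-2,7-dimethylocta-2,4,6-trienedial | O=C/C(C)=C/C=C/C=C(C)/C=O | starting material
17 | ylide of 15 (triphenylphosphoranylidene form) | C/C(=C\C=P(c1ccccc1)(c1ccccc1)c1ccccc1)/C=C/[C@@H]2[C@@H](C)[C@H](O)[C@H](O)CC2(C)C | intermediate
18 | (3R,4S,5R,6R,3'R,4'S,5'R,6'R)-5,6,5',6'-tetrahydro-β,β-carotene-3,4,3',4'-tetrol | CC(/C=C/C=C(C)/C=C/[C@@H]1[C@@H](C)[C@H](O)[C@H](O)CC1(C)C)=C\C=C\C=C(C)\C=C\C=C(C)\C=C\[C@@H]1[C@@H](C)[C@H](O)[C@H](O)CC1(C)C | intermediate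
19 | 3,4:3',4'-bis-O-(dibutylstannylene) acetal of 18 | CC(/C=C/C=C(C)/C=C/[C@@H]1[C@@H](C)[C@H](O[Sn]2(CCCC)CCCC)[C@H](O2)CC1(C)C)=C\C=C\C=C(C)\C=C\C=C(C)\C=C\[C@@H]1[C@@H](C)[C@H](O[Sn]2(CCCC)CCCC)[C@H](O2)CC1(C)C | intermediate
20 | bis(trimethylammonium) salt of 21 | CC(/C=C/C=C(C)/C=C/[C@@H]1[C@@H](C)[C@H](OS(=O)(=O)[O-])[C@H](O)CC1(C)C)=C\C=C\C=C(C)\C=C\C=C(C)\C=C\[C@@H]1[C@@H](C)[C@H](OS(=O)(=O)[O-])[C@H](O)CC1(C)C.C[NH+](C)C.C[NH+](C)C | intermediate
21 | (3R,4S,5R,6R,3'R,4'S,5'R,6'R)-5,6,5',6'-tetrahydro-β,β-carotene-3,4,3',4'-tetrol 4,4'-bis(hydrogen sulfate) | CC(/C=C/C=C(C)/C=C/[C@@H]1[C@@H](C)[C@H](OS(=O)(=O)O)[C@H](O)CC1(C)C)=C\C=C\C=C(C)\C=C\C=C(C)\C=C\[C@@H]1[C@@H](C)[C@H](OS(=O)(=O)O)[C@H](O)CC1(C)C | target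

## Count and risks
Total step count: 10. Longest linear sequence: 10 steps (1 to 21; 2, 5 and 16 are bought).

Steps most likely to fail:

1. Step 2 (carries the label). The doubly β-substituted chelate may react too slowly, so that Lewis-acid-induced oligomerisation of the diene, or erosion of endo and facial control, takes over. The fallback sets out from 5 and comes back at 9, using resolution through covalent diastereomers instead of asymmetric induction. Piperylene 5 and mesityl oxide (4-methylpent-3-en-2-one, CC(C)=CC(C)=O) are combined under AlCl3 catalysis in toluene, a known cycloaddition, to give the racemic cis ketone F1 together with its trans isomer. NaOMe in MeOH equilibrates the mixture to the racemic trans ketone F2. Haloform cleavage with NaOBr gives the racemic trans acid F3, and oxalyl chloride gives the racemic acid chloride F4. F4 acylates lithium amide 3 to give the wanted (1R,2S) trans imide F5 and its (1S,2R) diastereomer F6, which are separated by chromatography or crystallisation. LiBH4 reduction of F5 gives the trans alcohol F7, and Dess–Martin oxidation of F7 gives 9.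

2. Step 6. Iodonium formation and acetate opening may take place on the wrong ring face, or the methyl ketone may be iodinated at its α-carbon before the olefin is consumed. The fallback sets out from 10 and comes back at 12. mCPBA in CH2Cl2 epoxidises only the ring olefin, from the α face, to give the 3α,4α-epoxide F8. AcOH/NaOAc at 80 °C opens it trans-diaxially at C3 to the 3β-acetoxy-4α-alcohol F9. Dess–Martin oxidation gives the 3β-acetoxy-4-ketone F10. NaBH4 in MeOH/CH2Cl2 at −78 °C reduces this activated ketone in preference to the enone, by axial attack anti to the C3–O bond, to the equatorial 4β-alcohol, which is 12; methanolysis as in step 6 then gives 13.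

3. Step 10. Sulfation may lose regiocontrol (reaction at O3 or incomplete bis-sulfation), and the polyene may isomerise or degrade while the stannylene acetal is formed. The fallback sets out from 18 and comes back at 21, differentiating the hydroxyls by a protecting group instead of by tin. Trimethyl orthoacetate with PPTS in CH2Cl2 gives the bis(cyclic orthoacetate) F11. Aqueous AcOH at rt opens each orthoester to the axial ester and gives the 3,3'-diacetate F12 with free equatorial 4-hydroxyls. SO3·pyridine in DMF gives the bis(pyridinium) 4,4'-disulfate 3,3'-diacetate F13. K2CO3 in MeOH removes the acetates to give the dipotassium disulfate F14, and the acid resin of step 10 gives 21.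

## Further compounds
F1 | step 2 | rac-cis-1-(2,6,6-trimethylcyclohex-3-en-1-yl)ethanone (one enantiomer drawn) | CC(=O)[C@H]1[C@@H](C)C=CCC1(C)C
F2 | step 2 | rac-trans-1-(2,6,6-trimethylcyclohex-3-en-1-yl)ethanone (one enantiomer drawn) | CC(=O)[C@@H]1[C@@H](C)C=CCC1(C)C
F3 | step 2 | rac-trans-2,6,6-trimethylcyclohex-3-ene-1-carboxylic acid (one enantiomer drawn) | OC(=O)[C@@H]1[C@@H](C)C=CCC1(C)C
F4 | step 2 | rac-trans-2,6,6-trimethylcyclohex-3-ene-1-carbonyl chloride (one enantiomer drawn) | ClC(=O)[C@@H]1[C@@H](C)C=CCC1(C)C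
F5 | step 2 | (4S)-4-benzyl-3-{[(1R,2S)-2,6,6-trimethylcyclohex-3-en-1-yl]carbonyl}oxazolidin-2-one | O=C(N1[C@@H](Cc2ccccc2)COC1=O)[C@@H]3[C@@H](C)C=CCC3(C)C
F6 | step 2 | (4S)-4-benzyl-3-{[(1S,2R)-2,6,6-trimethylcyclohex-3-en-1-yl]carbonyl}oxazolidin-2-one | O=C(N1[C@@H](Cc2ccccc2)COC1=O)[C@H]3[C@H](C)C=CCC3(C)C
F7 | step 2 | [(1R,2S)-2,6,6-trimethylcyclohex-3-en-1-yl]methanol | OC[C@@H]1[C@@H](C)C=CCC1(C)C
F8 | step 6 | 3α,4α-epoxide of 10 (ring epoxide anti to the C6 side chain) | CC(=O)/C=C/[C@@H]1[C@@H](C)[C@H]2O[C@H]2CC1(C)C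
F9 | step 6 | (3E)-4-[(1R,2R,3R,4R)-4-acetoxy-3-hydroxy-2,6,6-trimethylcyclohexyl]but-3-en-2-one (3β-acetoxy, 4α-hydroxy) | CC(=O)/C=C/[C@@H]1[C@@H](C)[C@@H](O)[C@H](OC(C)=O)CC1(C)C
F10 | step 6 | (3E)-4-[(1R,2R,4R)-4-acetoxy-2,6,6-trimethyl-3-oxocyclohexyl]but-3-en-2-one | CC(=O)/C=C/[C@@H]1[C@@H](C)C(=O)[C@H](OC(C)=O)CC1(C)C
F11 | step 10 | 3,4:3',4'-bis-O-(1-methoxyethylidene) derivative of 18 (orthoester carbons unassigned) | CC(/C=C/C=C(C)/C=C/[C@@H]1[C@@H](C)[C@H](OC2(C)OC)[C@H](O2)CC1(C)C)=C\C=C\C=C(C)\C=C\C=C(C)\C=C\[C@@H]1[C@@H](C)[C@H](OC2(C)OC)[C@H](O2)CC1(C)C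
F12 | step 10 | 3,3'-di-O-acetate of 18 | CC(/C=C/C=C(C)/C=C/[C@@H]1[C@@H](C)[C@H](O)[C@H](OC(C)=O)CC1(C)C)=C\C=C\C=C(C)\C=C\C=C(C)\C=C\[C@@H]1[C@@H](C)[C@H](O)[C@H](OC(C)=O)CC1(C)C
F13 | step 10 | bis(pyridinium) 4,4'-disulfate of the 3,3'-di-O-acetate of 18 | CC(/C=C/C=C(C)/C=C/[C@@H]1[C@@H](C)[C@H](OS(=O)(=O)[O-])[C@H](OC(C)=O)CC1(C)C)=C\C=C\C=C(C)\C=C\C=C(C)\C=C\[C@@H]1[C@@H](C)[C@H](OS(=O)(=O)[O-])[C@H](OC(C)=O)CC1(C)C.c1cc[nH+]cc1.c1cc[nH+]cc1
F14 | step 10 | dipotassium salt of 21 | CC(/C=C/C=C(C)/C=C/[C@@H]1[C@@H](C)[C@H](OS(=O)(=O)[O-])[C@H](O)CC1(C)C)=C\C=C\C=C(C)\C=C\C=C(C)\C=C\[C@@H]1[C@@H](C)[C@H](OS(=O)(=O)[O-])[C@H](O)CC1(C)C.[K+].[K+]
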